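**Retrosynthetic overview**

1. Each half is numbered as a quinolizidine (N5, C1–C4, C6–C9, C9a); the target is (1R,3S,9S,9aR) in both halves, ring A is the piperidin-4-one and ring B the piperidine.
2. Target ⇒ two N5–C4 bonds (intramolecular aza-Michael, with C1, C3 and C9a then equilibrated) ⇒ 16-membered carbocycle 18 carrying two α-methylene ketones and two N-Boc piperidines.
3. 18 ⇒ two C1–C9a bonds: head-to-tail Mannich cyclodimerisation (piperidine iminium carbon plus ketone enol carbon) of two molecules of monomer 16.
4. 16 ⇒ (3S)-lactam 9 ⇒ Evans Michael addition of the azelaic half-ester imide 4 to acrylonitrile, which sets C9, the only centre not left to thermodynamic control.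
5. Ring order: ring B (step 3), then the 16-membered ring (step 8), then ring A (step 9), each formed twice.

Assumption: with both C9 centres S, the target (trans-fused rings, C1 and C3 substituents equatorial, C9 chain axial) is taken to be the most stable diastereomer, so equilibration of C1, C3 and C9a ends there.

**Route**

Step 1
Reactants: 1 azelaic acid monomethyl ester (9-methoxy-9-oxononanoic acid); 2 (4R)-4-benzyl-1,3-oxazolidin-2-one
Product: 4 (4R)-4-benzyl-3-(9-methoxy-9-oxononanoyl)-1,3-oxazolidin-2-one, via mixed pivalic anhydride 3 (not isolated)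
Conditions: PivCl, Et3N, THF, −20 °C; then 2, LiCl, −20 °C to rt
Reagents that add atoms: none
Why: Mixed-anhydride N-acylation of the LiCl-activated oxazolidinone (Evans auxiliary attachment) takes place only at the free acid terminus because the methyl ester is inert to pivaloyl chloride, and no stereocentre is formed.

Step 2
Reactants: 4 (4R)-4-benzyl-3-(9-methoxy-9-oxononanoyl)-1,3-oxazolidin-2-one; 5 acrylonitrile
Product: 7 methyl (8S)-8-{[(4R)-4-benzyl-2-oxo-1,3-oxazolidin-3-yl]carbonyl}-10-cyanodecanoate, via titanium enolate 6 (not isolated)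
Conditions: TiCl4, Ti(OiPr)4 (3:1, gives TiCl3(OiPr)), iPr2NEt, CH2Cl2, 0 °C; then acrylonitrile, 0 °C to rt
Reagents that add atoms: none
Why: Evans titanium-enolate Michael addition, in which the chelated Z-enolate of the imide (the distal ester is not enolised by this soft enolisation) adds to acrylonitrile on the face opposite the benzyl group and so sets the future C9 centre as S.

Step 3
Reactants: 7 methyl (8S)-8-{[(4R)-4-benzyl-2-oxo-1,3-oxazolidin-3-yl]carbonyl}-10-cyanodecanoate
Product: 9 methyl 7-[(3S)-2-oxopiperidin-3-yl]heptanoate, via primary amine 8 (not isolated)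
Conditions: H2 (4 atm), Raney Ni, MeOH, 50 °C
Reagents that add atoms: none
Why: Nitrile hydrogenation gives a primary amine that attacks the imide carbonyl in a 6-exo-trig reductive lactamisation, which builds ring B, expels the auxiliary and leaves the α-stereocentre untouched.

Step 4
Reactants: 9 methyl 7-[(3S)-2-oxopiperidin-3-yl]heptanoate
Product: 10 tert-butyl (3S)-3-(7-methoxy-7-oxoheptyl)-2-oxopiperidine-1-carboxylate
Conditions: Boc2O, DMAP (cat.), MeCN, rt
Reagents that add atoms: di-tert-butyl dicarbonate, CC(C)(C)OC(=O)OC(=O)OC(C)(C)C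
Why: DMAP-catalysed N-acylation of the lactam makes its carbonyl imide-like, so that it can be half-reduced and later ionised to an N-acyliminium ion, and no base able to epimerise C3 is present.

Step 5
Reactants: 10 tert-butyl (3S)-3-(7-methoxy-7-oxoheptyl)-2-oxopiperidine-1-carboxylate
Product: 12 tert-butyl (3S)-2-methoxy-3-(7-methoxy-7-oxoheptyl)piperidine-1-carboxylate, via hemiaminal 11 (not isolated)
Conditions: LiEt3BH (1.1 equiv), THF, −78 °C; then MeOH, PPTS (cat.), rt
Reagents that add atoms: methanol, CO
Why: Chemoselective partial reduction, in which LiEt3BH adds once to the activated N-Boc lactam carbonyl at −78 °C much faster than to the methyl ester, followed by acid-catalysed acetal exchange that stores the hemiaminal as an N,O-acetal whose new centre is an inconsequential epimer mixture.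

Step 6
Reactants: 12 tert-butyl (3S)-2-methoxy-3-(7-methoxy-7-oxoheptyl)piperidine-1-carboxylate; 13 isopropenylmagnesium bromide
Product: 15 tert-butyl (3S)-2-methoxy-3-(8-methyl-7-oxonon-8-en-1-yl)piperidine-1-carboxylate, via Weinreb amide 14 (not isolated)
Conditions: MeNH(OMe)·HCl, iPrMgCl, THF, −20 °C; then CH2=C(CH3)MgBr, −20 to 0 °C; cold aq. NH4Cl
Reagents that add atoms: none
Why: One-pot ester to Weinreb amide to ketone conversion, in which the magnesium amide of N,O-dimethylhydroxylamine gives the Weinreb amide and its chelated tetrahedral adduct with the alkenyl Grignard reagent collapses only on work-up, so no over-addition occurs.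

Step 7
Reactants: 15 tert-butyl (3S)-2-methoxy-3-(8-methyl-7-oxonon-8-en-1-yl)piperidine-1-carboxylate
Product: 16 tert-butyl (3S)-2-methoxy-3-[8-methyl-7-(trimethylsilyloxy)nona-6,8-dien-1-yl]piperidine-1-carboxylate
Conditions: LiN(iPr)2, TMSCl, THF, −78 °C (internal quench); Et3N, pentane work-up, used crude
Reagents that add atoms: chlorotrimethylsilane, C[Si](C)(C)Cl
Why: Kinetic deprotonation at the only enolisable α-position (the CH2 next to the carbonyl) with in situ O-silylation gives the cross-conjugated 2-silyloxy diene (silyl enol ether formation), and the C9 centre carries no acidic hydrogen.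

Step 8
Reactants: 16 tert-butyl (3S)-2-methoxy-3-[8-methyl-7-(trimethylsilyloxy)nona-6,8-dien-1-yl]piperidine-1-carboxylate (two molecules)
Product: 18 macrocyclic bis(N-Boc-piperidine) bis(α-methylene ketone), via linear dimer 17 (not isolated)
Conditions: TMSOTf (0.2 equiv), CH2Cl2 (0.01 M), −78 to −40 °C; Et3N quench
Reagents that add atoms: none
Why: Proposed new method: head-to-tail double Mukaiyama–Mannich cyclodimerisation, in which TMSOTf ionises the N,O-acetal to an N-acyliminium ion that is captured at C9a by the silyl enol ether carbon (C1) of a second molecule, because self-capture would need an eight-membered ring, and the second, now intramolecular, capture closes the 16-membered ring; the closest known reaction is the TMSOTf- or BF3-mediated addition of silyl enol ethers to N-Boc-2-methoxypiperidine, the C9 centres are retained because no base is present, and C1 and C9a form as a mixture that step 9 corrects.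

Step 9
Reactants: 18 macrocyclic bis(N-Boc-piperidine) bis(α-methylene ketone)
Product: 21 target bis-quinolizidinone, via macrocyclic bis-amine 19 (not isolated), via bis-quinolizidinone isomer mixture 20 (not isolated)
Conditions: TFA, CH2Cl2, 0 °C to rt; evaporate; then K2CO3, MeOH (0.005 M), 50 °C
Reagents that add atoms: none
Why: Boc cleavage frees the piperidine nitrogens, which close both rings A by 6-endo-trig aza-Michael addition to the α-methylene ketones, and in the basic protic medium C1 and C3 epimerise by enolisation and C9a by reversible retro-aza-Michael/aza-Michael ring opening (as in pelletierine), so the mixture funnels to the most stable isomer with C1 and C3 substituents equatorial on trans-fused rings while the non-acidic C9 centres stay S.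

**Compound list**

1 | azelaic acid monomethyl ester (9-methoxy-9-oxononanoic acid) | COC(=O)CCCCCCCC(=O)O | starting material
2 | (4R)-4-benzyl-1,3-oxazolidin-2-one | O=C1N[C@H](Cc2ccccc2)CO1 | starting material
3 | mixed anhydride of 1 with pivalic acid | COC(=O)CCCCCCCC(=O)OC(=O)C(C)(C)C | intermediate (not isolated)
4 | (4R)-4-benzyl-3-(9-methoxy-9-oxononanoyl)-1,3-oxazolidin-2-one | COC(=O)CCCCCCCC(=O)N1[C@H](Cc2ccccc2)COC1=O | intermediate
5 | acrylonitrile | C=CC#N | starting material
6 | (Z)-titanium enolate of 4, O–TiCl2(OiPr) | COC(=O)CCCCCC/C=C(\O[Ti](Cl)(Cl)OC(C)C)N1[C@H](Cc2ccccc2)COC1=O | intermediate (not isolated)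
7 | methyl (8S)-8-{[(4R)-4-benzyl-2-oxo-1,3-oxazolidin-3-yl]carbonyl}-10-cyanodecanoate | COC(=O)CCCCCC[C@@H](CCC#N)C(=O)N1[C@H](Cc2ccccc2)COC1=O | intermediate
8 | methyl (8S)-11-amino-8-{[(4R)-4-benzyl-2-oxo-1,3-oxazolidin-3-yl]carbonyl}undecanoate | COC(=O)CCCCCC[C@@H](CCCN)C(=O)N1[C@H](Cc2ccccc2)COC1=O | intermediate (not isolated)
9 | methyl 7-[(3S)-2-oxopiperidin-3-yl]heptanoate | COC(=O)CCCCCC[C@H]1CCCNC1=O | intermediate
10 | tert-butyl (3S)-3-(7-methoxy-7-oxoheptyl)-2-oxopiperidine-1-carboxylate | COC(=O)CCCCCC[C@H]1CCCN(C(=O)OC(C)(C)C)C1=O | intermediate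
11 | tert-butyl (3S)-2-hydroxy-3-(7-methoxy-7-oxoheptyl)piperidine-1-carboxylate (C2 epimers) | COC(=O)CCCCCC[C@H]1CCCN(C(=O)OC(C)(C)C)C1O | intermediate (not isolated)
12 | tert-butyl (3S)-2-methoxy-3-(7-methoxy-7-oxoheptyl)piperidine-1-carboxylate (C2 epimers) | COC(=O)CCCCCC[C@H]1CCCN(C(=O)OC(C)(C)C)C1OC | intermediate
13 | isopropenylmagnesium bromide | CC(=C)[Mg]Br | starting material
14 | tert-butyl (3S)-2-methoxy-3-{7-[methoxy(methyl)amino]-7-oxoheptyl}piperidine-1-carboxylate | CON(C)C(=O)CCCCCC[C@H]1CCCN(C(=O)OC(C)(C)C)C1OC | intermediate (not isolated)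
15 | tert-butyl (3S)-2-methoxy-3-(8-methyl-7-oxonon-8-en-1-yl)piperidine-1-carboxylate | CC(=C)C(=O)CCCCCC[C@H]1CCCN(C(=O)OC(C)(C)C)C1OC | intermediate
16 | tert-butyl (3S)-2-methoxy-3-[8-methyl-7-(trimethylsilyloxy)nona-6,8-dien-1-yl]piperidine-1-carboxylate | CC(=C)C(O[Si](C)(C)C)=CCCCCC[C@H]1CCCN(C(=O)OC(C)(C)C)C1OC | intermediate
17 | linear dimer: C1 of one unit (now a 2-methylacryloyl ketone, N,O-acetal intact) bonded to piperidine C2 of the second unit, which keeps its silyl dienol ether; C9 centres S, C1 and C9a epimers | CC(=C)C(=O)C(CCCCC[C@H]1CCCN(C(=O)OC(C)(C)C)C1OC)C1N(C(=O)OC(C)(C)C)CCC[C@@H]1CCCCCC=C(O[Si](C)(C)C)C(C)=C | intermediate (not isolated)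
18 | 16-membered carbocycle in which two CH(COC(CH3)=CH2)–(CH2)5 units alternate with two N-Boc-piperidine-2,3-diyl units (piperidine C2 = C9a bonded to the acyl-bearing CH = C1, piperidine C3 = C9, S); C1 and C9a epimers | CC(=C)C(=O)C1CCCCC[C@H]2CCCN(C(=O)OC(C)(C)C)C2C(C(=O)C(C)=C)CCCCC[C@H]2CCCN(C(=O)OC(C)(C)C)C21 | intermediate
19 | Boc-free 18 (bis-piperidine, formed as its bis(trifluoroacetate) and freed by K2CO3) | CC(=C)C(=O)C1CCCCC[C@H]2CCCNC2C(C(=O)C(C)=C)CCCCC[C@H]2CCCNC21 | intermediate (not isolated)
20 | bis-quinolizidinone with the target connectivity, both C9 centres S, mixture of C1, C3 and C9a epimers | CC1CN2CCC[C@@H]3CCCCCC4C(=O)C(C)CN5CCC[C@H](CCCCCC(C1=O)C32)C45 | intermediate (not isolated)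
21 | target: macrocyclic bis(3-methylquinolizidin-2-one), C1 of each half joined by (CH2)5 to C9 of the other, (1R,3S,9S,9aR) in both halves | C[C@H]1CN2CCC[C@@H]3CCCCC[C@H]4C(=O)[C@@H](C)CN5CCC[C@H](CCCCC[C@@H](C1=O)[C@@H]32)[C@H]45 | target

**Totals and risks**

Total step count: 9. Longest linear sequence: 9 steps (1 to 21).

Most likely to fail, in order:

Step 8, the cyclodimerisation. At 0.01 M the N-acyliminium ion may lose a proton to an enecarbamate, or oligomers and the eight-membered monomer ring may compete. The fallback sets out from 15 and reverses the bond order, nitrogen–carbon first and Mannich last. HCl in MeOH removes Boc and opens the N,O-acetal to the amino acetal salt (10S)-13-amino-10-(dimethoxymethyl)-2-methyltridec-1-en-3-one hydrochloride F5 (any HCl adduct of the enone reverts on neutralisation). Freeing the amine (Et3N, MeOH, 0.05 M, rt) gives head-to-tail double aza-Michael macrocyclisation to the 28-membered diamine (5S,19S)-5,19-bis(dimethoxymethyl)-13,27-dimethyl-1,15-diazacyclooctacosane-12,26-dione F6, which must be separated from the 14-membered monomer ring and oligomers. Aqueous 2 M HCl at 50 °C then unmasks the aldehydes, the cyclic iminium ions form and a double transannular Mannich reaction gives the isomer mixture 20, where the fallback comes back to the route for the base equilibration of step 9. In strong acid with no base present the iminium α-centre C9 should not epimerise.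

Step 9, the equilibration. The solution equilibrium may not favour the target strongly, or C9a may epimerise slowly under base. The fallback sets out from the isomer mixture 20 and replaces solution equilibrium by a crystallisation-induced diastereomer transformation. The mixture is heated with HCl (2.2 equiv) in EtOH, where the Mannich bond C1–C9a opens and closes reversibly, and is seeded so that the dihydrochloride of the target F7 crystallises while the mother liquor keeps equilibrating. NaHCO3 then frees the base, and the fallback comes back to the route at 21.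

Step 7, the silyl dienol ether. The amide base may add to or polymerise the vinyl ketone, and the diene is sensitive. The fallback sets out from 15 and masks the alkene first. Conjugate addition of thiophenol (PhSH, cat. Et3N, CH2Cl2) gives the sulfanyl ketone tert-butyl (3S)-2-methoxy-3-[8-methyl-7-oxo-9-(phenylsulfanyl)nonyl]piperidine-1-carboxylate F1. Kinetic enolisation on the CH2 side (LiN(iPr)2, TMSCl, THF, −78 °C) gives the silyl enol ether tert-butyl (3S)-2-methoxy-3-[8-methyl-9-(phenylsulfanyl)-7-(trimethylsilyloxy)non-6-en-1-yl]piperidine-1-carboxylate F2. The same TMSOTf-catalysed cyclodimerisation gives the bis(sulfanyl ketone) analogue of 18 F3, and TFA gives its Boc-free bis-piperidine F4. K2CO3 in MeOH then eliminates thiophenolate and regenerates the α-methylene ketones, which is compound 19, where the fallback comes back to the route.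

**Further compounds**

F1 | step 7 | tert-butyl (3S)-2-methoxy-3-[8-methyl-7-oxo-9-(phenylsulfanyl)nonyl]piperidine-1-carboxylate | CC(CSc1ccccc1)C(=O)CCCCCC[C@H]2CCCN(C(=O)OC(C)(C)C)C2OC
F2 | step 7 | tert-butyl (3S)-2-methoxy-3-[8-methyl-9-(phenylsulfanyl)-7-(trimethylsilyloxy)non-6-en-1-yl]piperidine-1-carboxylate | CC(CSc1ccccc1)C(O[Si](C)(C)C)=CCCCCC[C@H]2CCCN(C(=O)OC(C)(C)C)C2OC
F3 | step 7 | analogue of 18 with each 2-methylacryloyl group replaced by 2-methyl-3-(phenylsulfanyl)propanoyl | CC(CSc1ccccc1)C(=O)C1CCCCC[C@H]2CCCN(C(=O)OC(C)(C)C)C2C(C(=O)C(C)CSc2ccccc2)CCCCC[C@H]2CCCN(C(=O)OC(C)(C)C)C21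
F4 | step 7 | Boc-free F3 (bis-piperidine) | CC(CSc1ccccc1)C(=O)C1CCCCC[C@H]2CCCNC2C(C(=O)C(C)CSc2ccccc2)CCCCC[C@H]2CCCNC21
F5 | step 8 | (10S)-13-amino-10-(dimethoxymethyl)-2-methyltridec-1-en-3-one hydrochloride | CC(=C)C(=O)CCCCCC[C@@H](CCCN)C(OC)OC.Cl
F6 | step 8 | (5S,19S)-5,19-bis(dimethoxymethyl)-13,27-dimethyl-1,15-diazacyclooctacosane-12,26-dione | CC1CNCCC[C@@H](C(OC)OC)CCCCCCC(=O)C(C)CNCCC[C@@H](C(OC)OC)CCCCCCC1=O
F7 | step 9 | dihydrochloride of target 21 | C[C@H]1CN2CCC[C@@H]3CCCCC[C@H]4C(=O)[C@@H](C)CN5CCC[C@H](CCCCC[C@@H](C1=O)[C@@H]32)[C@H]45.Cl.Cl
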